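Late in these runs the question is what stands in the flask, not how fast it got there. In the west flask the forward step of electrophile with nucleophile, counted alone at the charged amounts, has a half-life of 0.61 h, against a run of 25 h.

    2 nucleophile → homo dimer (k1 = 0.46 /M/h)
    electrophile + nucleophile ⇌ acid set free + product (K2 = 0.70, k2 = 1.9 /M/h)
    nucleophile + product ⇌ idle adduct, settled at all times (K3 = 38 /M)
    nucleophile + acid set free ⇌ protonated nucleophile, settled at all times (K4 = 640 /M)

| flask | electrophile | nucleophile | time |
|---|---|---|---|
| west | 0.50 M | 0.600 M | 25 h |
| south-west | 0.50 M | 0.900 M | 25 h |
| north-west | 0.50 M | 1.30 M | 25 h |

* part of the electrophile that has reacted at the end, west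
* part of the electrophile that has reacted at the end, south-west
* part of the electrophile that has reacted at the end, north-west
* what raising the concentration of nucleophile from its lowest to its highest value here does to the part of the electrophile that has reacted (changes below 5 percentage points count as none) (no change / it falls / it rises)

- amounts and yields of product count idle adduct too
- for a step with 2 of a species take k times the square, and two of it per event
- run time (west): 25 h

I reckon by price. Acid set free and product both bind nucleophile: at the charge in west, equilibrium constant times c(nucleophile) is 380 for protonation and 23 for the idle adduct. Both figures hold at the charge and sink as c(nucleophile) falls, so 3 nucleophile per reacted electrophile is a ceiling: one that reacts, one protonated, one in the adduct. I charge that ceiling. Charge of nucleophile over 3 times charge of electrophile gives 40.0 % for west; call this the budget conversion. South-west gets 60.0 % and north-west 86.7 %, so at this price nucleophile is the limiting reagent in each flask.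

My colleague reckons by race. Just after the start in south-west, the forward step uses nucleophile 1.2 times as fast as the dimerisation, a selectivity factor close to even. Adding that loss to my price, the colleague gets 46.5 % for south-west. I answer that the dimerisation runs on the square of c(nucleophile) and the forward step on its first power, so the ratio grows as c(nucleophile) falls.

The forecast, made apart from us, gives 44 % for west, 57 % for south-west and 75 % for north-west, and for the trend, it rises. These are not my numbers, though its ground is my price: “Each unit of conversion ties up about three nucleophile”.

The simulation gives 45.3 % for west, 60.5 % for south-west and 75.7 % for north-west; from lowest to highest charge it rises, by 30 percentage points.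

West stands at 45.3 % against a budget of 40.0 %, and its idle adduct holds 16.7 % of the charged electrophile, less than the 45.3 % reacted, so the adduct's place in the price is not filled there. South-west stands at 60.5 % against a budget of 60.0 % and my colleague's 46.5 %, and north-west at 75.7 % against 86.7 %. A neighbour of south-west with 0.36 M of nucleophile gives 30.5 % against a budget of 24.0 %. In south-west the forward step and the dimerisation ran first, with half of their turnovers done by 0.338 h and 0.171 h; then, with free nucleophile at 2.51 % of its charge, the dimerisation crept on. My colleague's race has its region in long standing: by 250 h north-west has fallen to 64.9 %, with homo dimer at 0.243 M.

The constants are those of an exercise; no experiment stands behind them.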